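## Retrosynthetic overview

1. Target ⇒ 6β-alcohol **19** (acetylation) ⇒ 15,16-diol **18** (oxidative lactonization) ⇒ alkene-triol **16** (catalyst-controlled epoxidation of C13=C16, then 5-exo opening by the 9α-OH with inversion at C13) ⇒ 9α,11-spiro-epoxide **13** + isoprenol (C11–C12 bond).
2. **13** ⇒ trans-decalenone **8** by functional-group work on ring B only: γ-oxidation to the ene-dione, reduction, α-face hydride at C6, methylenation and α-face epoxidation at C9.
3. **8** ⇒ monocyclic iodide **7**: ring A is closed by the C3–C4 bond (hydrogen atom transfer to an isopropenyl group, nickel-mediated coupling of the tertiary C4 radical with a primary C3 iodide); **7** ⇒ (R)-carvone by two enolate alkylations at C10.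
4. Enabling feature: C4 of ring A is a quaternary carbon with two methyl groups, bonded directly to the ring-fusion methine C5, and C3 is an unsubstituted CH2. C4 and one of its methyl groups can therefore be the isopropenyl group that (R)-carvone (ring B; carbonyl = C9, ring methyl = C17) already carries on C5, while C3 ends a three-carbon arm on the quaternary C10.
5. Order of ring formation: ring B (from carvone) → ring A (step 4) → tetrahydrofuran (step 11) → lactone (step 12).

Key step: step 4

Remark: atoms are numbered as in the labdane skeleton of the target (C1–C10 decalin, C11–C16 side chain, C17 on C8, C18/C19 on C4, C20 on C10); the target is read as 5α-H, 6β-OAc, 8α-CH3, 9α-O, 10β-CH3, 13S, and the ligand enantiomer in step 11 is assumed to be the one that delivers the 13R epoxide.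

## Route

Step 1
Reactants: 1 (R)-carvone
Product: 3 6-methylcarvone (epimers at the new centre), via lithium dienolate 2 (not isolated)
Conditions: LiN(i-Pr)2, THF, −78 °C; then MeI, −78 to 0 °C
Reagents that add atoms: iodomethane, CI
Why: Kinetic α′-deprotonation gives the cross-conjugated lithium dienolate, which is C-methylated (enolate alkylation); the new centre (future C10) is not controlled and is erased in step 2.

Step 2
Reactants: 3 6-methylcarvone; 4 1-chloro-3-iodopropane
Product: 6 (5S,6S)-6-(3-chloropropyl)-2,6-dimethyl-5-(prop-1-en-2-yl)cyclohex-2-en-1-one, via lithium enolate 5 (not isolated)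
Conditions: LiN(i-Pr)2, THF, −78 °C; then 4, DMPU, −78 to 0 °C
Reagents that add atoms: none
Why: Enolate alkylation that forms the quaternary C10; the primary iodide end of 4 should react on the face anti to the pseudoaxial isopropenyl group on C5, which places the chain trans to the isopropenyl group (methyl cis), while the C–Cl bond survives.

Step 3
Reactants: 6 chloride
Product: 7 (5S,6S)-6-(3-iodopropyl)-2,6-dimethyl-5-(prop-1-en-2-yl)cyclohex-2-en-1-one
Conditions: NaI, acetone, reflux
Reagents that add atoms: sodium iodide, [Na+].[I-]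
Why: Finkelstein exchange (SN2 at the unhindered primary C3), driven by precipitation of NaCl, gives the iodide needed for activation by nickel.

Step 4
Reactants: 7 iodide
Product: 8 (4aS,8aS)-2,5,5,8a-tetramethyl-4a,5,6,7,8,8a-hexahydronaphthalen-1(4H)-one (trans-fused)
Conditions: Mn(dpm)3 (cat.; dpm = 2,2,6,6-tetramethylheptane-3,5-dionate), Ni(acac)2 (cat.), PhSiH3, K2CO3, 1,2-dichloroethane/hexafluoroisopropanol, 25 °C, high dilution
Reagents that add atoms: none
Why: Proposed new method: a manganese hydride formed from Mn(dpm)3 and PhSiH3 transfers a hydrogen atom to the terminal CH2 of the isopropenyl group (Markovnikov MHAT), which completes the second methyl group on C4 and leaves a tertiary radical at C4, while low-valent nickel activates the primary C3–I bond; the alkylnickel intermediate captures the C4 radical and reductive elimination from the resulting trivalent nickel dialkyl forms the C3–C4 bond. The closest known reaction type is the intermolecular manganese/nickel dual-catalytic MHAT hydroalkylation of 1,1-disubstituted alkenes with unactivated primary alkyl iodides, which gives acyclic quaternary carbons; the ring-closing mode on a tethered iodoalkene is the new element. Ring A closes as a six-membered ring by C(sp3)–C(sp3) coupling within a seven-membered nickelacycle (formally a 6-exo-tet substitution at C3 by the C4 radical), so the exo/endo competition of radical additions to π bonds does not arise. No new stereocentre is formed (C4 carries two methyl groups, C3 is CH2); the trans ring fusion follows from the trans arrangement of the C5 and C10 arms fixed in step 2, which can only bridge diequatorially. The step needs hydrogen atom transfer to the electron-rich 1,1-disubstituted alkene in preference to the enone, and C–C coupling in preference to simple reduction of the radical or of the iodide; the first rests on the polarity match of the hydride with the isopropenyl group, the second on the 1,6-relationship of C4 and C3 on a ring, the quaternary C10 (Thorpe–Ingold effect) and high dilution.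

Step 5
Reactants: 8 decalenone
Product: 9 (4aS,8aS)-2,5,5,8a-tetramethyl-4a,5,6,7,8,8a-hexahydronaphthalene-1,4-dione (ene-dione, C6 and C9 carbonyls)
Conditions: Pd(OH)2/C (cat.), t-BuOOH, K2CO3, CH2Cl2, 4 °C
Reagents that add atoms: tert-butyl hydroperoxide, CC(C)(C)OO
Why: γ-Oxidation of an α,β-enone to the 1,4-ene-dione (allylic peroxidation at C6, the only allylic ring methylene, then loss of tert-butanol); solid K2CO3 at low temperature should not enolize C5, so the trans fusion is kept.

Step 6
Reactants: 9 ene-dione
Product: 10 (4aS,8aS)-2,5,5,8a-tetramethyloctahydronaphthalene-1,4-dione (C8 epimers)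
Conditions: Zn dust, AcOH, 25 °C
Reagents that add atoms: none
Why: Dissolving-metal conjugate reduction of the ene-dione saturates C7–C8 and leaves both ketones; C8 is corrected in step 7, and the short, weakly acidic conditions should not epimerize C5.

Step 7
Reactants: 10 dione
Product: 11 (2R,4R,4aS,8aS)-4-hydroxy-2,5,5,8a-tetramethyloctahydronaphthalen-1(2H)-one (6β-OH, 8α-CH3, C9 ketone)
Conditions: NaBH4, MeOH/CH2Cl2, −20 °C; then NaOMe, MeOH, 25 °C
Reagents that add atoms: none
Why: Hydride reduction of the C6 ketone in preference to the C9 ketone (flanked by quaternary C10 and tertiary C8), from the α face because the β face is blocked by the axial methyl groups on C4 and C10, gives the axial 6β-alcohol; NaOMe then equilibrates C8 to the equatorial 8α-methyl epimer, C5 no longer being enolizable.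

Step 8
Reactants: 11 hydroxy ketone
Product: 12 (1R,3R,4aS,8aS)-3,4a,8,8-tetramethyl-4-methylidenedecahydronaphthalen-1-ol (C9=C11 exocyclic alkene)
Conditions: Ph3PCH3Br, KOtBu (excess), toluene, 90 °C
Reagents that add atoms: methyltriphenylphosphonium bromide, C[P+](c1ccccc1)(c1ccccc1)c1ccccc1.[Br-]
Why: Wittig methylenation of the hindered ketone under forcing conditions with excess ylide (the C6 alkoxide is a spectator); C8 stays in its thermodynamic configuration.

Step 9
Reactants: 12 exocyclic alkene
Product: 13 9α,11-epoxide of 12 (oxygen α and axial on C9, C11 β; 6β-OH, 8α-CH3)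
Conditions: mCPBA, NaHCO3, CH2Cl2, 0 °C
Reagents that add atoms: 3-chloroperoxybenzoic acid, O=C(OO)c1cccc(Cl)c1
Why: Prilezhaev epoxidation from the α face, anti to the axial C10 methyl group that shields the β face, which sets C9 with oxygen α and C11 β.

Step 10
Reactants: 13 spiro-epoxide (as its lithium alkoxide); 14 3-methylbut-3-en-1-ol (isoprenol)
Product: 16 (5S,6R,8R,9R,10S)-labd-13(16)-ene-6,9,15-triol, via dilithio isoprenol dianion 15 (not isolated)
Conditions: 14, n-BuLi (2 equiv), TMEDA, Et2O/hexane, 0 to 25 °C; then 13 (pre-treated with n-BuLi, 1 equiv), THF, −78 to 25 °C; H2O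
Reagents that add atoms: none
Why: The symmetrical 2-substituted allyl anion opens the epoxide by SN2 attack at the primary C11 (epoxide opening by an allyllithium), which forms C11–C12 and releases the 9α-tertiary alkoxide without touching C9.

Step 11
Reactants: 16 alkene-triol
Product: 18 (13S)-9α,13-epoxylabdane-6β,15,16-triol, via 13R-epoxide 17 (not isolated)
Conditions: Hf(OtBu)4 (cat.), C2-symmetric bishydroxamic acid ligand from trans-1,2-diaminocyclohexane (cat.), cumene hydroperoxide, DMPU, 4 Å molecular sieves, toluene, 0 °C; then camphorsulfonic acid (cat.), CH2Cl2, 0 °C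
Reagents that add atoms: cumene hydroperoxide, CC(C)(OO)c1ccccc1
Why: Catalyst-controlled asymmetric epoxidation of the homoallylic alcohol (directed by the C15 OH) should give the 13R epoxide; acid then triggers 5-exo-tet opening by the 9α-OH at the tertiary C13 with inversion, which sets 13S and closes the tetrahydrofuran.

Step 12
Reactants: 18 triol
Product: 19 (13S)-6β-hydroxy-9α,13-epoxylabdane lactone, carbonyl at C15, ring oxygen on C16
Conditions: TEMPO (cat.), PhI(OAc)2, CH2Cl2, 25 °C
Reagents that add atoms: none
Why: Oxidative lactonization of a 1,4-diol: the unhindered primary C15 alcohol is oxidized first, the aldehyde forms the five-membered lactol with the C16 OH and is oxidized on to the lactone; the neopentyl C16 OH and the hindered axial C6 OH react more slowly.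

Step 13
Reactants: 19 deacetyl derivative of the target
Product: 20 target
Conditions: Ac2O, DMAP (cat.), pyridine, 45 °C
Reagents that add atoms: acetic anhydride, CC(=O)OC(C)=O
Why: DMAP-catalysed acylation of the only free hydroxyl group, the hindered axial 6β-OH, under weakly basic conditions that should leave the β-alkoxy lactone intact.

## Compound list

1 | (R)-(−)-carvone, (5R)-2-methyl-5-(prop-1-en-2-yl)cyclohex-2-en-1-one | C1C=C(C)C(=O)C[C@@H]1C(C)=C | starting material
2 | lithium cross-conjugated dienolate of 1 | C1C=C(C)C([O-])=C[C@@H]1C(C)=C.[Li+] | intermediate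
3 | 6-methylcarvone, (5R)-2,6-dimethyl-5-(prop-1-en-2-yl)cyclohex-2-en-1-one, C6 epimers | C1C=C(C)C(=O)C(C)[C@@H]1C(C)=C | intermediate
4 | 1-chloro-3-iodopropane | ClCCCI | starting material
5 | lithium enolate of 3 | C1C=C(C)C([O-])=C(C)[C@@H]1C(C)=C.[Li+] | intermediate
6 | (5S,6S)-6-(3-chloropropyl)-2,6-dimethyl-5-(prop-1-en-2-yl)cyclohex-2-en-1-one | C1C=C(C)C(=O)[C@@](C)(CCCCl)[C@@H]1C(C)=C | intermediate
7 | (5S,6S)-6-(3-iodopropyl)-2,6-dimethyl-5-(prop-1-en-2-yl)cyclohex-2-en-1-one | C1C=C(C)C(=O)[C@@](C)(CCCI)[C@@H]1C(C)=C | intermediate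
8 | (4aS,8aS)-2,5,5,8a-tetramethyl-4a,5,6,7,8,8a-hexahydronaphthalen-1(4H)-one | C1C=C(C)C(=O)[C@@]2(C)CCCC(C)(C)[C@H]12 | intermediate
9 | (4aS,8aS)-2,5,5,8a-tetramethyl-4a,5,6,7,8,8a-hexahydronaphthalene-1,4-dione | O=C1C=C(C)C(=O)[C@@]2(C)CCCC(C)(C)[C@H]12 | intermediate
10 | (4aS,8aS)-2,5,5,8a-tetramethyloctahydronaphthalene-1,4-dione, C2 (= C8) epimers | O=C1CC(C)C(=O)[C@@]2(C)CCCC(C)(C)[C@H]12 | intermediate
11 | (2R,4R,4aS,8aS)-4-hydroxy-2,5,5,8a-tetramethyloctahydronaphthalen-1(2H)-one | O[C@@H]1C[C@@H](C)C(=O)[C@@]2(C)CCCC(C)(C)[C@H]12 | intermediate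
12 | (1R,3R,4aS,8aS)-3,4a,8,8-tetramethyl-4-methylidenedecahydronaphthalen-1-ol | O[C@@H]1C[C@@H](C)C(=C)[C@@]2(C)CCCC(C)(C)[C@H]12 | intermediate
13 | 9α,11-epoxide of 12 (spiro-oxirane on C9, oxygen α; 6β-OH, 8α-CH3) | O[C@@H]1C[C@@H](C)[C@]2(CO2)[C@@]2(C)CCCC(C)(C)[C@H]12 | intermediate
14 | 3-methylbut-3-en-1-ol (isoprenol) | CC(=C)CCO | starting material
15 | dilithium salt of 14 (alkoxide and 2-substituted allyl anion) | [Li+].[Li+].[CH2-]C(=C)CC[O-] | intermediate
16 | (5S,6R,8R,9R,10S)-labd-13(16)-ene-6,9,15-triol | O[C@@H]1C[C@@H](C)[C@](O)(CCC(=C)CCO)[C@@]2(C)CCCC(C)(C)[C@H]12 | intermediate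
17 | (13R)-13,16-epoxylabdane-6β,9α,15-triol | O[C@@H]1C[C@@H](C)[C@](O)(CC[C@]3(CO3)CCO)[C@@]2(C)CCCC(C)(C)[C@H]12 | intermediate
18 | (13S)-9α,13-epoxylabdane-6β,15,16-triol | O[C@@H]1C[C@@H](C)[C@]2(CC[C@@](CO)(CCO)O2)[C@@]2(C)CCCC(C)(C)[C@H]12 | intermediate
19 | (13S)-6β-hydroxy-9α,13-epoxylabdane lactone (C15 carbonyl, oxygen on C16) | O[C@@H]1C[C@@H](C)[C@]2(CC[C@]3(COC(=O)C3)O2)[C@@]2(C)CCCC(C)(C)[C@H]12 | intermediate
20 | target, (5S,6R,8R,9R,10S,13S) | CC(=O)O[C@@H]1C[C@@H](C)[C@]2(CC[C@]3(COC(=O)C3)O2)[C@@]2(C)CCCC(C)(C)[C@H]12 | target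

## Step count and risks

Total step count: 13. Longest linear sequence: 13 steps, from (R)-carvone.

Steps most likely to fail:

**Step 4.** The tertiary C4 radical may be reduced to an isopropyl group, the C3–I bond may be hydrodehalogenated, or hydrogen atom transfer may go to the enone, before the two carbons meet at nickel. The fallback replaces the nickel coupling by a radical conjugate addition and sets out from 3. Enolate 5 is alkylated with methyl 2-(bromomethyl)acrylate (LiN(i-Pr)2, THF, −78 °C; again anti to the isopropenyl group) to give methyl 2-{[(1S,6S)-1,3-dimethyl-2-oxo-6-(prop-1-en-2-yl)cyclohex-3-en-1-yl]methyl}prop-2-enoate F1. Fe(acac)3 and PhSiH3 in EtOH/ethylene glycol at 60 °C then effect an MHAT-initiated 6-endo Giese cyclization: the C4 radical adds to C3, the β-carbon of the acrylate, which closes ring A by the same C3–C4 bond and gives the bicyclic methyl ester F2 (both C2 epimers). Saponification (LiOH, THF/H2O) gives the acid F3, which is converted (N-hydroxypyridine-2-thione, DCC) into the thiohydroxamate ester F4. Barton decarboxylation (t-BuSH, visible light) removes the carboxyl group and returns to the route at 8.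

**Step 10.** The basic allyl anion may isomerize the epoxide to an allylic alcohol by deprotonation at C8, or SN2 attack at the neopentyl-type C11 may be too slow. The fallback is a radical allylation and sets out from 13. LiI/AcOH in THF opens the epoxide at C11 to the 11-iodo-6β,9α-diol F5. Separately, dianion 15 is quenched with Bu3SnCl to give tributyl[2-(2-hydroxyethyl)prop-2-en-1-yl]stannane F6. Keck radical allylation of F5 with F6 (AIBN, benzene, 80 °C) forms the C11–C12 bond through the primary C11 radical, which is insensitive to the steric hindrance and is neutral, and returns to the route at 16.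

**Step 11.** The catalyst may control the face of the 1,1-disubstituted C13=C16 alkene poorly, which would leave C13 as a mixture. The fallback gives up reagent control and sets out from 16. Achiral directed epoxidation (VO(acac)2, t-BuOOH) and then camphorsulfonic acid give 18 together with its C13 epimer, (13R)-9α,13-epoxylabdane-6β,15,16-triol F8, through 17 and the (13S)-13,16-epoxide F7. Both are lactonized as in step 12 to 19 and the 13-epi lactone F9, which are separated. F9 is then treated with DBU: β-elimination of the C9 alkoxide (retro-oxa-Michael) opens it to 6β,9α-dihydroxylabd-13-en-15,16-olide F10, and re-closure by oxa-Michael addition regenerates both spiro-ethers, so that repeated equilibration and separation returns the material to the route at 19.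

## Further compounds

F1 | step 4 | methyl 2-{[(1S,6S)-1,3-dimethyl-2-oxo-6-(prop-1-en-2-yl)cyclohex-3-en-1-yl]methyl}prop-2-enoate | C1C=C(C)C(=O)[C@@](C)(CC(=C)C(=O)OC)[C@@H]1C(C)=C
F2 | step 4 | methyl (4aS,8aS)-4,4,7,8a-tetramethyl-8-oxo-1,2,3,4,4a,5,8,8a-octahydronaphthalene-2-carboxylate, C2 epimers | C1C=C(C)C(=O)[C@@]2(C)CC(C(=O)OC)CC(C)(C)[C@H]12
F3 | step 4 | (4aS,8aS)-4,4,7,8a-tetramethyl-8-oxo-1,2,3,4,4a,5,8,8a-octahydronaphthalene-2-carboxylic acid, C2 epimers | C1C=C(C)C(=O)[C@@]2(C)CC(C(O)=O)CC(C)(C)[C@H]12
F4 | step 4 | 2-thioxopyridin-1(2H)-yl ester of F3 (Barton ester) | C1C=C(C)C(=O)[C@@]2(C)CC(C(=O)ON3C=CC=CC3=S)CC(C)(C)[C@H]12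
F5 | step 10 | 11-iodo-6β,9α-diol from 13 (iodohydrin; 8α-CH3) | O[C@@H]1C[C@@H](C)[C@](O)(CI)[C@@]2(C)CCCC(C)(C)[C@H]12
F6 | step 10 | tributyl[2-(2-hydroxyethyl)prop-2-en-1-yl]stannane | OCCC(=C)C[Sn](CCCC)(CCCC)CCCC
F7 | step 11 | (13S)-13,16-epoxylabdane-6β,9α,15-triol | O[C@@H]1C[C@@H](C)[C@](O)(CC[C@@]3(CO3)CCO)[C@@]2(C)CCCC(C)(C)[C@H]12
F8 | step 11 | (13R)-9α,13-epoxylabdane-6β,15,16-triol | O[C@@H]1C[C@@H](C)[C@]2(CC[C@](CO)(CCO)O2)[C@@]2(C)CCCC(C)(C)[C@H]12
F9 | step 11 | 13-epi-deacetyl derivative of the target (13R) | O[C@@H]1C[C@@H](C)[C@]2(CC[C@@]3(COC(=O)C3)O2)[C@@]2(C)CCCC(C)(C)[C@H]12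
F10 | step 11 | 6β,9α-dihydroxylabd-13-en-15,16-olide (C15 carbonyl, butenolide) | O[C@@H]1C[C@@H](C)[C@](O)(CCC3=CC(=O)OC3)[C@@]2(C)CCCC(C)(C)[C@H]12
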